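The runs are simulated with made-up constants, and the scatter is random.

At early times the birch run moves fast: starting complex reads 23.5 % at 6.00 min, then stands near 18.0 % up to 80.0 min. An exchange runs at a constant times c(starting complex) c(incoming ligand), so a rate that dies with starting complex still present points to c(incoming ligand). I therefore read incoming ligand as the limiting reagent in the oak, birch and maple runs and reckon each of their plateaus as a budget.

| flask | starting complex | incoming ligand | leaving ligand | capture agent | protic impurity | remark | time |
|---|---|---|---|---|---|---|---|
| oak | 0.50 M | 0.44 M | 0.50 M | 0.50 M | 0.025 M | run made earlier |  |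
| birch | 0.50 M | 0.82 M | 0.50 M | 0.50 M | 0.025 M | run made earlier |  |
| maple | 0.50 M | 1 M | 0.50 M | 0.50 M | 0.025 M | run made earlier |  |
| Saturday's | 0.50 M | 0.500 M | 0.500 M | 0.500 M | 0.0250 M |  | 2.0 h |
| Wednesday's | 0.50 M | 0.600 M | 0.500 M | 0.500 M | 0.0250 M |  | 2.0 h |
| Monday's | 0.50 M | 1.25 M | 0.500 M | 0.500 M | 0.0250 M |  | 2.0 h |

- oak (time / min: complex with two exchanged / %, starting complex / %): 8.00: 12.4, 43.4; 20.0: 12.3, 41.6; 40.0: 12.6, 41.5; 60.0: 12.1, 42.2; 80.0: 11.6, 41.7
- birch (time / min: complex with two exchanged / %, starting complex / %): 6.00: 14.4, 23.5; 12.0: 13.3, 19.0; 25.0: 11.9, 18.3; 40.0: 11.8, 18.2; 80.0: 11.9, 18.0
- maple (time / min: complex with two exchanged / %, starting complex / %): 8.00: 12.1, 14.8; 20.0: 7.6, 10.0; 40.0: 7.4, 9.3; 60.0: 7.0, 9.0; 80.0: 7.2, 8.8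

(each reading ± 0.5 percentage points)

* which of these holds the largest part of the starting complex at the end of Saturday's (starting complex / complex with one exchanged / complex with three exchanged / complex with two exchanged)
* which of these holds the largest part of the starting complex at the end of Wednesday's (starting complex / complex with one exchanged / complex with three exchanged / complex with two exchanged)
* which of these holds the largest part of the starting complex at the end of Monday's (starting complex / complex with one exchanged / complex with three exchanged / complex with two exchanged)
* complex with two exchanged at the end of Saturday's, in percent of the starting complex charged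

- steps under discussion: protic impurity + starting complex -> quenched substrate; starting complex + incoming ligand -> leaving ligand + complex with one exchanged; complex with one exchanged + capture agent -> trapped intermediate; complex with two exchanged + incoming ligand -> leaving ligand + complex with three exchanged; complex with one exchanged + incoming ligand -> leaving ligand + complex with two exchanged

Every exchange spends one incoming ligand, and a complex can take a first, second and third. The oak run's last reading gives 1.65 for what I call the ligand price: the charge of incoming ligand divided by the concentration of starting complex lost to exchange. That loss is the charge less the remainder and less the impurity's share of 5.00 %, which I assume is wholly consumed. The birch run gives 2.13 and the maple run 2.32.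

On a straight line between oak and birch, Saturday's price is 1.73, which leaves 37.1 % starting complex. Wednesday's price is 1.85, which leaves 30.2 %. For Monday's, I estimate that clearing the starting complex at maple's price costs 1.10 M, less than the 1.25 M charged.

The forecast names starting complex for Saturday's, starting complex for Wednesday's and complex with three exchanged for Monday's, with 12.7 % two-exchanged complex in Saturday's (11.3 % to 14.2 %). Its ground is: “The plateaus fit irreversible consumption that stops when incoming ligand runs out.”

The flasks give starting complex, starting complex and complex with three exchanged, with 13.0 % for Saturday's, so the forecast holds on all four.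

    protic impurity + starting complex → quenched substrate (k = 15.0 L mol⁻¹ min⁻¹)
    starting complex + incoming ligand → leaving ligand + complex with one exchanged (k = 0.830 L mol⁻¹ min⁻¹)
    complex with one exchanged + capture agent → trapped intermediate (k = 0.550 L mol⁻¹ min⁻¹)
    complex with two exchanged + incoming ligand → leaving ligand + complex with three exchanged (k = 1.50 L mol⁻¹ min⁻¹)
    complex with one exchanged + incoming ligand → leaving ligand + complex with two exchanged (k = 2.00 L mol⁻¹ min⁻¹)

Saturday's is at rest, with 0 % of its incoming ligand left. Its starting complex stands at 37.1 % at 1.00 h and 37.1 % at 20.0 h, and ten times the time leaves complex with two exchanged at 13.0 %. Saturday's own price, reckoned from its end, is 1.73.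

A neighbour of Saturday's charged with 2.0 M of starting complex lies beyond the readings, but extending the line in equivalents of ligand gives a price of 1.25 and 78.8 % starting complex left. That neighbour ends with 79 % of its charged starting complex still there.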